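Ring A is disconnected at C7–C8. C7 is the one sp2 carbon of ring A and carries the C14 methylidene, so it can be the enol triflate carbon of a methyl ketone on the spiro carbon C6, while C8 is the terminal carbon of a vinyl group on the C10 carbinol. In one operation, 9-BBN hydroboration and palladium-catalysed B-alkyl Suzuki coupling form C7–C8, close ring A between the quaternary carbons C6 and C11 and leave C7=C14 exocyclic. The precursor is a 4-methylcyclohex-3-ene (ring B) whose C6 bears the vinyl triflate and a CMe2–CH(OTBS)–CH=CH2 arm; C10 is fixed first, then C6 by a catalytic enantioselective Diels–Alder reaction.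

Key step: step 12

Remark on numbering: chamigrene numbers are used throughout (ring A = C6–C7(=C14)–C8–C9–C10–C11, ring B = C6–C1–C2–C3–C4–C5), also for the open-chain intermediates.

Assumption: the (S)-oxazaborolidinium catalyst of step 8 is taken to shield the same face of the 2-tert-alkyl acrolein 11 as it does for 2-methyl- and 2-bromoacrolein; if the sense were opposite, the (R)-catalyst would be used.

Step 1
Reactants: 1 isobutyraldehyde; 2 prenyl bromide (1-bromo-3-methylbut-2-ene)
Product: 3 2,2,5-trimethylhex-4-enal
Conditions: 50% aq. NaOH, Bu4NI (5 mol%), PhMe, 60 °C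
Reagents that add atoms: none
Why: Phase-transfer C-alkylation of the isobutyraldehyde enolate (SN2 at the primary allylic bromide) installs the gem-dimethyl carbon C11 and a prenyl arm that serves as a masked C7 aldehyde, and the product has no α-hydrogen left for further reaction.

Step 2
Reactants: 3 2,2,5-trimethylhex-4-enal; 4 vinylmagnesium bromide
Product: 5 (±)-4,4,7-trimethylocta-1,6-dien-3-ol
Conditions: THF, −78 → 0 °C; aq. NH4Cl
Reagents that add atoms: none
Why: Grignard 1,2-addition to the non-enolisable aldehyde forms the C10 carbinol with its C9=C8 vinyl group; the racemic centre is erased in step 3.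

Step 3
Reactants: 5 (±)-4,4,7-trimethylocta-1,6-dien-3-ol
Product: 6 4,4,7-trimethylocta-1,6-dien-3-one
Conditions: Dess–Martin periodinane, CH2Cl2, 0 °C → rt
Reagents that add atoms: none
Why: Dess–Martin oxidation of the secondary allylic alcohol gives the vinyl ketone, which cannot enolise toward the quaternary C11 and is used at once.

Step 4
Reactants: 6 4,4,7-trimethylocta-1,6-dien-3-one
Product: 7 (3R)-4,4,7-trimethylocta-1,6-dien-3-ol
Conditions: (S)-1-methyl-3,3-diphenyltetrahydro-1H,3H-pyrrolo[1,2-c][1,3,2]oxazaborole [(S)-Me-CBS, 15 mol%], catecholborane (1.5 equiv), PhMe, −78 → −30 °C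
Reagents that add atoms: none
Why: Corey–Bakshi–Shibata reduction in which the tert-alkyl group takes the large-group position and vinyl the small one, so hydride reaches one carbonyl face and C10 is set as (R) by reagent control, while catecholborane leaves both alkenes alone at this temperature.

Step 5
Reactants: 7 (3R)-4,4,7-trimethylocta-1,6-dien-3-ol
Product: 8 (3R)-3-(tert-butyldimethylsilyloxy)-4,4,7-trimethylocta-1,6-diene
Conditions: TBSOTf, 2,6-lutidine, CH2Cl2, −78 → 0 °C
Reagents that add atoms: tert-butyldimethylsilyl trifluoromethanesulfonate, CC(C)(C)[Si](C)(C)OS(=O)(=O)C(F)(F)F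
Why: Silylation of the hindered secondary hydroxyl with the silyl triflate protects C10–O through the later organometallic, basic and oxidative steps and prevents lactol formation once the C7 aldehyde is unmasked.

Step 6
Reactants: 8 (3R)-3-(tert-butyldimethylsilyloxy)-4,4,7-trimethylocta-1,6-diene
Product: 10 (4R)-4-(tert-butyldimethylsilyloxy)-3,3-dimethylhex-5-enal, via secondary ozonide 9 (not isolated)
Conditions: O3 (1.0 equiv), CH2Cl2, −78 °C; then Me2S, −78 °C → rt
Reagents that add atoms: ozone, [O-][O+]=O
Why: Ozonolysis is much faster at the electron-rich trisubstituted prenyl alkene than at the monosubstituted vinyl group, which is deactivated by the allylic silyloxy group and shielded by C11, so one equivalent of ozone cleaves only the prenyl alkene and reduction of ozonide 9 unmasks the C7 aldehyde.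

Step 7
Reactants: 10 (4R)-4-(tert-butyldimethylsilyloxy)-3,3-dimethylhex-5-enal
Product: 11 (4R)-4-(tert-butyldimethylsilyloxy)-3,3-dimethyl-2-methylidenehex-5-enal
Conditions: 37% aq. CH2O, pyrrolidine (20 mol%), propionic acid (20 mol%), i-PrOH, 45 °C
Reagents that add atoms: formaldehyde, C=O
Why: Amine-catalysed Mannich condensation with formaldehyde and elimination (α-methylenation of an aldehyde) turns the C6 methylene into the 2-substituted acrolein unit C5=C6–C7HO; the temperature is held at or below 45 °C because the product is a 3-silyloxy-1,5-diene that could undergo Cope rearrangement on stronger heating.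

Step 8
Reactants: 11 (4R)-4-(tert-butyldimethylsilyloxy)-3,3-dimethyl-2-methylidenehex-5-enal; 12 isoprene
Product: 13 (1S)-1-[(3R)-3-(tert-butyldimethylsilyloxy)-2-methylpent-4-en-2-yl]-4-methylcyclohex-3-ene-1-carbaldehyde
Conditions: isoprene (5 equiv), (S)-3,3-diphenyl-1-(o-tolyl)tetrahydro-1H,3H-pyrrolo[1,2-c][1,3,2]oxazaborole (20 mol%) activated with Tf2NH (16 mol%), CH2Cl2, −78 → −20 °C
Reagents that add atoms: none
Why: Lewis acid-catalysed Diels–Alder reaction of a 2-substituted acrolein, in which isoprene adds with para orientation (C3 methyl opposite C6) and the chiral oxazaborolidinium cation blocks one face of the bound enal so that C6 is set by catalyst control; because C10 is already fixed, any C6 epimer is a diastereomer and is removed by chromatography.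

Step 9
Reactants: 13 (1S)-1-[(3R)-3-(tert-butyldimethylsilyloxy)-2-methylpent-4-en-2-yl]-4-methylcyclohex-3-ene-1-carbaldehyde
Product: 14 1-{(1S)-1-[(3R)-3-(tert-butyldimethylsilyloxy)-2-methylpent-4-en-2-yl]-4-methylcyclohex-3-en-1-yl}ethan-1-ol (both carbinol epimers)
Conditions: MeMgBr, THF, −78 → 0 °C; aq. NH4Cl
Reagents that add atoms: methylmagnesium bromide, C[Mg]Br
Why: Grignard 1,2-addition to the non-enolisable neopentylic aldehyde adds the C14 carbon; the new C7 carbinol centre forms as both epimers and is removed in step 10.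

Step 10
Reactants: 14 1-{(1S)-1-[(3R)-3-(tert-butyldimethylsilyloxy)-2-methylpent-4-en-2-yl]-4-methylcyclohex-3-en-1-yl}ethan-1-ol
Product: 15 1-{(1S)-1-[(3R)-3-(tert-butyldimethylsilyloxy)-2-methylpent-4-en-2-yl]-4-methylcyclohex-3-en-1-yl}ethan-1-one
Conditions: Dess–Martin periodinane, CH2Cl2, rt
Reagents that add atoms: none
Why: Dess–Martin oxidation converts both carbinol epimers into the single C7 methyl ketone without touching the alkenes or the silyl ether.

Step 11
Reactants: 15 1-{(1S)-1-[(3R)-3-(tert-butyldimethylsilyloxy)-2-methylpent-4-en-2-yl]-4-methylcyclohex-3-en-1-yl}ethan-1-one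
Product: 17 1-{(1S)-1-[(3R)-3-(tert-butyldimethylsilyloxy)-2-methylpent-4-en-2-yl]-4-methylcyclohex-3-en-1-yl}ethenyl trifluoromethanesulfonate, via potassium enolate 16 (not isolated)
Conditions: KN(SiMe3)2, THF, −78 °C; then PhNTf2, −78 → 0 °C
Reagents that add atoms: N-phenylbis(trifluoromethanesulfonimide), O=S(=O)(N(c1ccccc1)S(=O)(=O)C(F)(F)F)C(F)(F)F
Why: Enol triflate formation: deprotonation can occur only at the methyl group because C6 is quaternary, and O-sulfonylation of enolate 16 fixes the C7=C14 double bond.

Step 12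
Reactants: 17 1-{(1S)-1-[(3R)-3-(tert-butyldimethylsilyloxy)-2-methylpent-4-en-2-yl]-4-methylcyclohex-3-en-1-yl}ethenyl trifluoromethanesulfonate
Product: 19 (6R,10R)-10-(tert-butyldimethylsilyloxy)chamigra-2,7(14)-diene, via B-alkyl-9-BBN borane 18 (not isolated)
Conditions: 9-BBN (1.5 equiv), THF, 0 °C → rt; then PdCl2(dppf) (10 mol%), Cs2CO3 (3 equiv), DMF/THF/H2O, 0.01 M, 60 °C
Reagents that add atoms: none
Why: 9-BBN adds to the only monosubstituted alkene with boron on C8 (anti-Markovnikov) to give borane 18; zerovalent palladium formed from PdCl2(dppf) then inserts into the C7–O bond of the triflate, the carbonate-activated borane hands its primary C8 alkyl group to palladium, and reductive elimination forms C7–C8. The closest known reaction type is the intramolecular B-alkyl Suzuki–Miyaura coupling of alkenyl halides and triflates, which closes five- and six-membered rings bearing an exocyclic methylene. Ring A closes by reductive elimination from a seven-membered palladacycle (Pd, C7, C6, C11, C10, C9, C8), giving the six-membered carbocycle with C7=C14 exocyclic. No stereocentre is formed, and C6 and C10 pass through unchanged. The step needs chemoselective hydroboration, which the bulk of 9-BBN secures (C8=C9 reacts before the trisubstituted C2=C3 alkene and the electron-poor 1,1-disubstituted enol triflate), and it needs cyclisation to outrun β-hydride elimination and intermolecular coupling, which the bidentate dppf ligand, high dilution and the two quaternary carbons C6 and C11 in the tether favour.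

Step 13
Reactants: 19 (6R,10R)-10-(tert-butyldimethylsilyloxy)chamigra-2,7(14)-diene
Product: 20 (6R,10R)-chamigra-2,7(14)-dien-10-ol
Conditions: Bu4NF, THF, 50 °C
Reagents that add atoms: none
Why: Fluoride-mediated desilylation frees the hindered C10 hydroxyl under basic conditions that do not isomerise the exocyclic C7=C14 alkene.

Step 14
Reactants: 20 (6R,10R)-chamigra-2,7(14)-dien-10-ol
Product: 21 (6R,10S)-10-bromochamigra-2,7(14)-diene
Conditions: CBr4 (3 equiv), PPh3 (3 equiv), PhMe, 0 → 60 °C
Reagents that add atoms: carbon tetrabromide, BrC(Br)(Br)Br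
Why: Appel reaction, in which the alkoxyphosphonium ion at C10 is displaced by bromide from the rear (SN2), inverting the (10R)-alcohol to the (10S)-bromide; the neopentylic position makes the displacement slow, hence the excess reagent and gentle heating.

Step 15
Reactants: 21 (6R,10S)-10-bromochamigra-2,7(14)-diene
Product: 22 (2R,3R,6R,10S)-2,10-dibromochamigr-7(14)-en-3-ol (target)
Conditions: NBS (1.05 equiv), acetone/H2O 4:1, 0 °C, dark
Reagents that add atoms: N-bromosuccinimide, O=C1CCC(=O)N1Br; water, O
Why: Bromohydrin formation, in which Br+ should add to the more electron-rich trisubstituted C2=C3 alkene on the face anti to the axial C7 arm of ring B (whose C14 methylene lies over C2) and water should open the bromonium ion at the tertiary C3 from the opposite face (Markovnikov, anti addition), setting C2 (Br cis to C11) and C3 (OH cis to C7) together while the hindered C7=C14 alkene is left.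

Compound list
1 | isobutyraldehyde | CC(C)C=O | starting material
2 | prenyl bromide (1-bromo-3-methylbut-2-ene) | CC(C)=CCBr | starting material
3 | 2,2,5-trimethylhex-4-enal | CC(C)=CCC(C)(C)C=O | intermediate
4 | vinylmagnesium bromide | C=C[Mg]Br | starting material
5 | (±)-4,4,7-trimethylocta-1,6-dien-3-ol | C=CC(O)C(C)(C)CC=C(C)C | intermediate
6 | 4,4,7-trimethylocta-1,6-dien-3-one | C=CC(=O)C(C)(C)CC=C(C)C | intermediate
7 | (3R)-4,4,7-trimethylocta-1,6-dien-3-ol | C=C[C@@H](O)C(C)(C)CC=C(C)C | intermediate
8 | (3R)-3-(tert-butyldimethylsilyloxy)-4,4,7-trimethylocta-1,6-diene | C=C[C@@H](O[Si](C)(C)C(C)(C)C)C(C)(C)CC=C(C)C | intermediate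
9 | 3-[(3R)-3-(tert-butyldimethylsilyloxy)-2,2-dimethylpent-4-en-1-yl]-5,5-dimethyl-1,2,4-trioxolane (secondary ozonide) | CC1(C)OC(CC(C)(C)[C@H](O[Si](C)(C)C(C)(C)C)C=C)OO1 | intermediate (not isolated)
10 | (4R)-4-(tert-butyldimethylsilyloxy)-3,3-dimethylhex-5-enal | O=CCC(C)(C)[C@H](O[Si](C)(C)C(C)(C)C)C=C | intermediate
11 | (4R)-4-(tert-butyldimethylsilyloxy)-3,3-dimethyl-2-methylidenehex-5-enal | C=C(C=O)C(C)(C)[C@H](O[Si](C)(C)C(C)(C)C)C=C | intermediate
12 | isoprene | C=CC(C)=C | starting material
13 | (1S)-1-[(3R)-3-(tert-butyldimethylsilyloxy)-2-methylpent-4-en-2-yl]-4-methylcyclohex-3-ene-1-carbaldehyde | O=C[C@]1(CCC(C)=CC1)C(C)(C)[C@H](O[Si](C)(C)C(C)(C)C)C=C | intermediate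
14 | 1-{(1S)-1-[(3R)-3-(tert-butyldimethylsilyloxy)-2-methylpent-4-en-2-yl]-4-methylcyclohex-3-en-1-yl}ethan-1-ol, both carbinol epimers | CC(O)[C@]1(CCC(C)=CC1)C(C)(C)[C@H](O[Si](C)(C)C(C)(C)C)C=C | intermediate
15 | 1-{(1S)-1-[(3R)-3-(tert-butyldimethylsilyloxy)-2-methylpent-4-en-2-yl]-4-methylcyclohex-3-en-1-yl}ethan-1-one | CC(=O)[C@]1(CCC(C)=CC1)C(C)(C)[C@H](O[Si](C)(C)C(C)(C)C)C=C | intermediate
16 | potassium enolate of 15 (potassium 1-substituted ethen-1-olate) | [K+].C=C([O-])[C@]1(CCC(C)=CC1)C(C)(C)[C@H](O[Si](C)(C)C(C)(C)C)C=C | intermediate (not isolated)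
17 | 1-{(1S)-1-[(3R)-3-(tert-butyldimethylsilyloxy)-2-methylpent-4-en-2-yl]-4-methylcyclohex-3-en-1-yl}ethenyl trifluoromethanesulfonate | C=C(OS(=O)(=O)C(F)(F)F)[C@]1(CCC(C)=CC1)C(C)(C)[C@H](O[Si](C)(C)C(C)(C)C)C=C | intermediate (precursor of the key step)
18 | 17 carrying a 9-borabicyclo[3.3.1]nonan-9-yl group on C8 in place of the vinyl double bond (C8H2–C9H2) | C=C(OS(=O)(=O)C(F)(F)F)[C@]1(CCC(C)=CC1)C(C)(C)[C@H](O[Si](C)(C)C(C)(C)C)CCB1C2CCCC1CCC2 | intermediate (not isolated)
19 | (6R,10R)-10-(tert-butyldimethylsilyloxy)chamigra-2,7(14)-diene | C=C1CC[C@@H](O[Si](C)(C)C(C)(C)C)C(C)(C)[C@@]12CCC(C)=CC2 | intermediate (product of the key step)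
20 | (6R,10R)-chamigra-2,7(14)-dien-10-ol | C=C1CC[C@@H](O)C(C)(C)[C@@]12CCC(C)=CC2 | intermediate
21 | (6R,10S)-10-bromochamigra-2,7(14)-diene | C=C1CC[C@H](Br)C(C)(C)[C@@]12CCC(C)=CC2 | intermediate
22 | (2R,3R,6R,10S)-2,10-dibromochamigr-7(14)-en-3-ol | C=C1CC[C@H](Br)C(C)(C)[C@@]12CC[C@@](C)(O)[C@H](Br)C2 | target

Total step count: 15
Longest linear sequence: 15 steps (1 to 22)

Steps most likely to fail

First, step 15. Bromonium formation may show poor facial selectivity, water may open the ion at C2 instead of C3, or the exocyclic alkene may be attacked. The fallback sets out from 21 and uses a Woodward cis-hydroxylation (I2, AgOAc, wet AcOH). Iodine adds to C2=C3 from the open face, acetate opens the iodonium ion trans, and the neighbouring acetate then displaces iodide with inversion, so both oxygens end on the face of C7 whichever carbon the acetate attacked first. This should give the hydroxy acetate F1. K2CO3 in MeOH then gives the diol F2, MsCl/Et3N sulfonylates only the secondary C2 hydroxyl to give the mesylate F3, and LiBr in DMF displaces the axial mesylate with inversion, which comes back to the route at 22.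

Second, step 14. Rear-side attack at the neopentylic C10 is slow, so elimination toward C9 or a 1,2-methyl shift from C11 may overtake substitution. The fallback sets out from 20 and separates activation from displacement: Tf2O and 2,6-di-tert-butylpyridine at −78 °C give the triflate F4, which is displaced cold by Bu4NBr in toluene with inversion, coming back to the route at 21.

Third, step 12. Oxidative addition at the triflate next to the quaternary C6 may be slow, so the borane could protodeboronate, the alkylpalladium could undergo β-hydride elimination, or intermolecular coupling could give oligomers. The fallback sets out from 17 and replaces boron by zinc. Hydroboration to 18 and oxidation with NaBO3·4H2O give the primary alcohol F5. I2, PPh3 and imidazole give the primary iodide F6, and Zn dust in DMA gives the alkylzinc iodide F7. An intramolecular Negishi coupling with Pd(PPh3)4 then forms the same C7–C8 bond and comes back to the route at 19.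

Further compounds
F1 | step 15 | (2S,3R,6R,10S)-10-bromo-3-hydroxychamigr-7(14)-en-2-yl acetate | C=C1CC[C@H](Br)C(C)(C)[C@@]12CC[C@@](C)(O)[C@@H](OC(C)=O)C2
F2 | step 15 | (2S,3R,6R,10S)-10-bromochamigr-7(14)-ene-2,3-diol | C=C1CC[C@H](Br)C(C)(C)[C@@]12CC[C@@](C)(O)[C@@H](O)C2
F3 | step 15 | (2S,3R,6R,10S)-10-bromo-3-hydroxychamigr-7(14)-en-2-yl methanesulfonate | C=C1CC[C@H](Br)C(C)(C)[C@@]12CC[C@@](C)(O)[C@@H](OS(C)(=O)=O)C2
F4 | step 14 | (6R,10R)-chamigra-2,7(14)-dien-10-yl trifluoromethanesulfonate | C=C1CC[C@@H](OS(=O)(=O)C(F)(F)F)C(C)(C)[C@@]12CCC(C)=CC2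
F5 | step 12 | 1-{(1S)-1-[(3R)-3-(tert-butyldimethylsilyloxy)-5-hydroxy-2-methylpentan-2-yl]-4-methylcyclohex-3-en-1-yl}ethenyl trifluoromethanesulfonate | C=C(OS(=O)(=O)C(F)(F)F)[C@]1(CCC(C)=CC1)C(C)(C)[C@H](O[Si](C)(C)C(C)(C)C)CCO
F6 | step 12 | 1-{(1S)-1-[(3R)-3-(tert-butyldimethylsilyloxy)-5-iodo-2-methylpentan-2-yl]-4-methylcyclohex-3-en-1-yl}ethenyl trifluoromethanesulfonate | C=C(OS(=O)(=O)C(F)(F)F)[C@]1(CCC(C)=CC1)C(C)(C)[C@H](O[Si](C)(C)C(C)(C)C)CCI
F7 | step 12 | alkylzinc iodide from F6 (iodozincio group on C8) | C=C(OS(=O)(=O)C(F)(F)F)[C@]1(CCC(C)=CC1)C(C)(C)[C@H](O[Si](C)(C)C(C)(C)C)CC[Zn]I
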